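The benzene ring is made, not bought: its C1–C6 and C2–C3 bonds are disconnected to 3,4-dimethoxyfuran and pent-1-yn-3-one. A single operation, furan–ynone [4+2] cycloaddition followed by Lewis-acid opening of the oxygen bridge, closes the six-membered carbocycle and delivers the aryl ethyl ketone with its phenol already distinguished from the two methyl ethers. The feature exploited is the substitution pattern of that ring: the C3 hydroxyl oxygen is the furan ring oxygen, the C4 and C5 methoxy groups are those of the symmetrical furan, and C1 (bearing the side chain) and C2 are the alkyne carbons. Asymmetric transfer hydrogenation then sets the (S)-carbinol, which is acylated with a separately built (Z,Z)-acid.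

Key step: step 6

Remark: pent-1-yn-3-ol is used as the racemate because step 5 removes its stereocentre, and the (Z,Z)-acid partner is assumed not to be purchasable, so it is built in steps 9–13.

Step 1
Reactants: 1 dimethyl diglycolate (dimethyl 2,2'-oxydiacetate); 2 dimethyl oxalate
Product: 3 dimethyl 3,4-dihydroxyfuran-2,5-dicarboxylate
Conditions: NaOMe (2.2 equiv), MeOH, reflux; aq. HCl work-up
Reagents that add atoms: none
Why: Hinsberg furan synthesis, in which two Claisen condensations join the α-carbons of 1 to the two carbonyl carbons of 2 and the disodium dienolate that precipitates is protonated on work-up to the aromatic dihydroxyfuran.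

Step 2
Reactants: 3 dimethyl 3,4-dihydroxyfuran-2,5-dicarboxylate
Product: 4 dimethyl 3,4-dimethoxyfuran-2,5-dicarboxylate
Conditions: MeI (3 equiv), K2CO3, DMF, 40 °C
Reagents that add atoms: iodomethane, CI
Why: Williamson-type O-methylation of the two acidic enolic hydroxyl groups, which behave as vinylogous carbonic acids and should alkylate cleanly on oxygen under carbonate conditions.

Step 3
Reactants: 4 dimethyl 3,4-dimethoxyfuran-2,5-dicarboxylate
Product: 5 3,4-dimethoxyfuran-2,5-dicarboxylic acid
Conditions: NaOH, H2O/MeOH, reflux; aq. HCl to pH 1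
Reagents that add atoms: sodium hydroxide, [Na+].[OH-]
Why: Saponification of both methyl esters by acyl–oxygen cleavage, the furan being stable to aqueous base and the diacid precipitating on acidification.

Step 4
Reactants: 5 3,4-dimethoxyfuran-2,5-dicarboxylic acid
Product: 6 3,4-dimethoxyfuran
Conditions: Cu powder (0.1 equiv), quinoline, 190–200 °C, product distilled out under N2
Reagents that add atoms: none
Why: Cu-mediated protodecarboxylation of furan-2-carboxylic acids in quinoline, a standard route to free furan α-positions, with the volatile, acid-sensitive furan removed from the hot medium as it forms.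

Step 5
Reactants: 7 pent-1-yn-3-ol (racemic)
Product: 8 pent-1-yn-3-one
Conditions: IBX (1.2 equiv), EtOAc, 75 °C; filtration, fractional distillation
Reagents that add atoms: none
Why: IBX oxidation of a secondary propargylic alcohol under neutral, non-nucleophilic conditions that the base-sensitive terminal ynone should tolerate.

Step 6
Reactants: 6 3,4-dimethoxyfuran; 8 pent-1-yn-3-one
Product: 10 1-(3-hydroxy-4,5-dimethoxyphenyl)propan-1-one, via oxanorbornadiene ketone 9 (not isolated)
Conditions: 8 (1.5 equiv), BHT (cat.), toluene, 60 °C; then BF3·OEt2 (0.2 equiv), CH2Cl2, −40 to 0 °C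
Reagents that add atoms: none
Why: The electron-rich, C2v-symmetric furan 6 adds suprafacially across the electron-poor alkyne of 8 in a concerted, asynchronous normal-demand [4+2] cycloaddition; this intermolecular ring closure makes the six-membered carbocycle by bonding the two furan α-carbons to the two alkyne carbons (arene C1–C6 and C2–C3), and the symmetry of the diene allows only one constitution for 9. BF3, a monodentate Lewis acid that cannot chelate the ketone and bridge oxygens, then ionises the bridgehead C–O bond beside the acyl-bearing alkene carbon, because only that cleavage gives a pentadienyl cation whose charge rests on a methoxy-bearing carbon as an oxocarbenium ion while the acyl-bearing carbon sits at a nodal position; loss of the proton from the remaining oxygen-bearing bridgehead aromatises the ring. The closest known reaction type is the Diels–Alder addition of furans to acetylenic esters and ketones followed by acid-catalysed isomerisation of the 7-oxanorbornadiene to a meta-acyl phenol. The two bridgehead stereocentres of 9 form as a racemate and vanish on aromatisation, so no stereocontrol is required. The selectivities needed are the direction of bridge opening (hydroxyl meta, not ortho, to the ketone), secured by the acyl group, and cycloaddition in preference to conjugate addition of the furan α-carbon to the ynone, secured by running the cycloaddition acid-free and adding BF3 only once 9 has formed.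

Step 7
Reactants: 10 1-(3-hydroxy-4,5-dimethoxyphenyl)propan-1-one
Product: 11 1-{3-[(tert-butyldimethylsilyl)oxy]-4,5-dimethoxyphenyl}propan-1-one
Conditions: TBSCl, imidazole, DMF, rt
Reagents that add atoms: tert-butyldimethylsilyl chloride, CC(C)(C)[Si](C)(C)Cl
Why: Imidazole-promoted silylation masks the phenol for the later acylation as an aryl silyl ether that should survive the acidic formate medium of step 8 and triethylamine at 80 °C in step 14.

Step 8
Reactants: 11 1-{3-[(tert-butyldimethylsilyl)oxy]-4,5-dimethoxyphenyl}propan-1-one
Product: 12 (1S)-1-{3-[(tert-butyldimethylsilyl)oxy]-4,5-dimethoxyphenyl}propan-1-ol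
Conditions: RuCl(p-cymene)[(S,S)-TsDPEN] (1 mol%), HCO2H/Et3N (5:2), EtOAc, 30 °C
Reagents that add atoms: none
Why: Asymmetric transfer hydrogenation of the Noyori–Ikariya type, in which the (S,S)-ligand and the CH/π contact between the η6-arene and the aryl group in the six-membered outer-sphere transition state direct hydride to the Re face of the aryl ethyl ketone and should give the (S)-carbinol.

Step 9
Reactants: 13 (E)-but-2-enal (crotonaldehyde)
Product: 15 (2Z)-2-bromobut-2-enal, via 2,3-dibromobutanal 14 (not isolated)
Conditions: Br2, CH2Cl2, −10 °C; then Et3N, 0 °C to rt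
Reagents that add atoms: bromine, BrBr
Why: α-Bromination of an enal by addition–elimination, where anti addition of bromine and triethylamine-induced E1cB loss of the β-bromide should give the thermodynamically preferred Z isomer with methyl cis to bromine and trans to the formyl group.

Step 10
Reactants: 15 (2Z)-2-bromobut-2-enal
Product: 16 (2Z)-2-bromobut-2-en-1-ol
Conditions: NaBH4, CeCl3·7H2O, MeOH, 0 °C
Reagents that add atoms: none
Why: Luche reduction delivers hydride 1,2 to the enal and should leave the vinyl bromide and the alkene geometry untouched.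

Step 11
Reactants: 16 (2Z)-2-bromobut-2-en-1-ol
Product: 17 4-methoxybenzyl (2Z)-2-(hydroxymethyl)but-2-enoate
Conditions: CO (1 atm), Pd(OAc)2 (3 mol%), Xantphos (3 mol%), 4-MeOC6H4CH2OH (3 equiv), Et3N (2 equiv), toluene, 70 °C
Reagents that add atoms: carbon monoxide, [C-]#[O+]; 4-methoxybenzyl alcohol, COc1ccc(CO)cc1
Why: Alkoxycarbonylation of a vinyl bromide, in which oxidative addition of the C–Br bond to zerovalent palladium, CO insertion and alcoholysis of the acyl–palladium all retain alkene geometry, so the bromine cis to methyl becomes the ester carbonyl cis to methyl (the Z enoate), while the excess primary benzylic alcohol should outcompete four-membered lactonisation by the free hydroxyl.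

Step 12
Reactants: 17 4-methoxybenzyl (2Z)-2-(hydroxymethyl)but-2-enoate; 18 angelic acid, (2Z)-2-methylbut-2-enoic acid
Product: 20 4-methoxybenzyl (2Z)-2-({[(2Z)-2-methylbut-2-enoyl]oxy}methyl)but-2-enoate, via angelic 2,4,6-trichlorobenzoic anhydride 19 (not isolated)
Conditions: 18, 2,4,6-Cl3C6H2COCl, Et3N, toluene, rt; then 17, 80 °C
Reagents that add atoms: none
Why: Yamaguchi esterification run without DMAP, in which the primary allylic alcohol attacks the unhindered angeloyl carbonyl of 19 and the absence of a nucleophilic catalyst should avoid both angelate-to-tiglate isomerisation and SN2′ attack on the 2-(acyloxymethyl)enoate.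

Step 13
Reactants: 20 4-methoxybenzyl (2Z)-2-({[(2Z)-2-methylbut-2-enoyl]oxy}methyl)but-2-enoate
Product: 21 (2Z)-2-({[(2Z)-2-methylbut-2-enoyl]oxy}methyl)but-2-enoic acid
Conditions: TFA, anisole, CH2Cl2, 0 °C
Reagents that add atoms: none
Why: Acidolysis of the 4-methoxybenzyl ester through its stabilised benzylic cation, trapped by anisole, should free the acid without hydrolytic conditions that could not tell it from the angelate ester.

Step 14
Reactants: 12 (1S)-1-{3-[(tert-butyldimethylsilyl)oxy]-4,5-dimethoxyphenyl}propan-1-ol; 21 (2Z)-2-({[(2Z)-2-methylbut-2-enoyl]oxy}methyl)but-2-enoic acid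
Product: 23 (1S)-1-{3-[(tert-butyldimethylsilyl)oxy]-4,5-dimethoxyphenyl}propyl (2Z)-2-({[(2Z)-2-methylbut-2-enoyl]oxy}methyl)but-2-enoate, via dienoic 2,4,6-trichlorobenzoic anhydride 22 (not isolated)
Conditions: 21 (1.5 equiv), 2,4,6-Cl3C6H2COCl, Et3N, toluene, rt; then 12, 80 °C
Reagents that add atoms: none
Why: DMAP-free Yamaguchi esterification in which the hydroxyl oxygen of 12 attacks the enoyl carbonyl of 22, so the C–O bond at the stereocentre is never broken and the (S) configuration is retained, while omitting DMAP should protect both Z alkenes and the allylic angelate.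

Step 15
Reactants: 23 (1S)-1-{3-[(tert-butyldimethylsilyl)oxy]-4,5-dimethoxyphenyl}propyl (2Z)-2-({[(2Z)-2-methylbut-2-enoyl]oxy}methyl)but-2-enoate
Product: 24 (1S)-1-(3-hydroxy-4,5-dimethoxyphenyl)propyl (2Z)-2-({[(2Z)-2-methylbut-2-enoyl]oxy}methyl)but-2-enoate (CNP0282120.1)
Conditions: TBAF, AcOH (1:1), THF, 0 °C
Reagents that add atoms: none
Why: Fluoride-induced cleavage of the aryl silyl ether, buffered with acetic acid so that neither phenoxide nor basic fluoride should attack the esters, isomerise the Z alkenes or disturb the benzylic C–O bond.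

Compound list
1 | dimethyl diglycolate (dimethyl 2,2'-oxydiacetate) | COC(=O)COCC(=O)OC | starting material
2 | dimethyl oxalate | COC(=O)C(=O)OC | starting material
3 | dimethyl 3,4-dihydroxyfuran-2,5-dicarboxylate | COC(=O)c1oc(C(=O)OC)c(O)c1O | intermediate
4 | dimethyl 3,4-dimethoxyfuran-2,5-dicarboxylate | COC(=O)c1oc(C(=O)OC)c(OC)c1OC | intermediate
5 | 3,4-dimethoxyfuran-2,5-dicarboxylic acid | COc1c(C(=O)O)oc(C(=O)O)c1OC | intermediate
6 | 3,4-dimethoxyfuran | COc1cocc1OC | intermediate
7 | pent-1-yn-3-ol (racemic) | CCC(O)C#C | starting material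
8 | pent-1-yn-3-one | CCC(=O)C#C | intermediate
9 | 1-(5,6-dimethoxy-7-oxabicyclo[2.2.1]hepta-2,5-dien-2-yl)propan-1-one (racemic, not isolated) | CCC(=O)C1=CC2OC1C(OC)=C2OC | intermediate
10 | 1-(3-hydroxy-4,5-dimethoxyphenyl)propan-1-one | CCC(=O)c1cc(O)c(OC)c(OC)c1 | intermediate
11 | 1-{3-[(tert-butyldimethylsilyl)oxy]-4,5-dimethoxyphenyl}propan-1-one | CCC(=O)c1cc(O[Si](C)(C)C(C)(C)C)c(OC)c(OC)c1 | intermediate
12 | (1S)-1-{3-[(tert-butyldimethylsilyl)oxy]-4,5-dimethoxyphenyl}propan-1-ol | O[C@@H](CC)c1cc(O[Si](C)(C)C(C)(C)C)c(OC)c(OC)c1 | intermediate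
13 | (E)-but-2-enal (crotonaldehyde) | C/C=C/C=O | starting material
14 | 2,3-dibromobutanal (racemic, not isolated) | CC(Br)C(Br)C=O | intermediate
15 | (2Z)-2-bromobut-2-enal | C/C=C(\Br)C=O | intermediate
16 | (2Z)-2-bromobut-2-en-1-ol | C/C=C(\Br)CO | intermediate
17 | 4-methoxybenzyl (2Z)-2-(hydroxymethyl)but-2-enoate | C/C=C(/CO)C(=O)OCc1ccc(OC)cc1 | intermediate
18 | angelic acid, (2Z)-2-methylbut-2-enoic acid | C/C=C(/C)C(=O)O | starting material
19 | (2Z)-2-methylbut-2-enoic 2,4,6-trichlorobenzoic anhydride (not isolated) | C/C=C(/C)C(=O)OC(=O)c1c(Cl)cc(Cl)cc1Cl | intermediate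
20 | 4-methoxybenzyl (2Z)-2-({[(2Z)-2-methylbut-2-enoyl]oxy}methyl)but-2-enoate | C/C=C(/C)C(=O)OC/C(=C/C)C(=O)OCc1ccc(OC)cc1 | intermediate
21 | (2Z)-2-({[(2Z)-2-methylbut-2-enoyl]oxy}methyl)but-2-enoic acid | C/C=C(/C)C(=O)OC/C(=C/C)C(=O)O | intermediate
22 | (2Z)-2-({[(2Z)-2-methylbut-2-enoyl]oxy}methyl)but-2-enoic 2,4,6-trichlorobenzoic anhydride (not isolated) | C/C=C(/C)C(=O)OC/C(=C/C)C(=O)OC(=O)c1c(Cl)cc(Cl)cc1Cl | intermediate
23 | (1S)-1-{3-[(tert-butyldimethylsilyl)oxy]-4,5-dimethoxyphenyl}propyl (2Z)-2-({[(2Z)-2-methylbut-2-enoyl]oxy}methyl)but-2-enoate | C/C=C(/C)C(=O)OC/C(=C/C)C(=O)O[C@@H](CC)c1cc(O[Si](C)(C)C(C)(C)C)c(OC)c(OC)c1 | intermediate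
24 | (1S)-1-(3-hydroxy-4,5-dimethoxyphenyl)propyl (2Z)-2-({[(2Z)-2-methylbut-2-enoyl]oxy}methyl)but-2-enoate | C/C=C(/C)C(=O)OC/C(=C/C)C(=O)O[C@@H](CC)c1cc(O)c(OC)c(OC)c1 | target

Total step count: 15. Longest linear sequence: 9 steps (steps 1, 2, 3, 4, 6, 7, 8, 14, 15); the acid branch (steps 9–13) joins at step 14.

Steps most likely to fail

Step 6. Conjugate (Friedel–Crafts-type) addition of the nucleophilic furan α-carbon to the ynone, or oligomerisation of the terminal ynone, may outrun cycloaddition, and ionisation of the other bridgehead C–O bond would divert material to the ortho-hydroxy ketone. The fallback no longer carries the ketone through the cycloaddition. It sets out from 6: thermal Diels–Alder addition of the more robust methyl propiolate should give methyl 5,6-dimethoxy-7-oxabicyclo[2.2.1]hepta-2,5-diene-2-carboxylate F1, which BF3·OEt2 should isomerise to methyl 3-hydroxy-4,5-dimethoxybenzoate F2, the meta-hydroxy benzoate being the established outcome for propiolate adducts. Silylation (TBSCl, imidazole) would give methyl 3-[(tert-butyldimethylsilyl)oxy]-4,5-dimethoxybenzoate F3. Aminolysis with MeNH(OMe)·HCl and i-PrMgCl would give the Weinreb amide 3-[(tert-butyldimethylsilyl)oxy]-N,4,5-trimethoxy-N-methylbenzamide F4, and EtMgBr would convert it into ketone 11, where the route is rejoined.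

Step 14. Z-to-E isomerisation of the but-2-enoyl unit during carboxyl activation, SN2′ loss of the allylic angelate, or sluggish acylation of the secondary benzylic alcohol without a nucleophilic catalyst may erode the coupling. The fallback uses the acid as a nucleophile so that its carbonyl is never activated. It sets out from 11: transfer hydrogenation with the enantiomeric catalyst RuCl(p-cymene)[(R,R)-TsDPEN] should give (1R)-1-{3-[(tert-butyldimethylsilyl)oxy]-4,5-dimethoxyphenyl}propan-1-ol F5. Mitsunobu esterification with acid 21 (PPh3 and DIAD premixed at −20 °C, toluene) should then proceed with inversion at the benzylic carbon and come back to the route at 23; partial ionisation of the electron-rich benzylic centre is the risk accepted in exchange.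

Step 11. Acylation of the unprotected hydroxyl by the acyl–palladium (lactonisation or oligomeric esters), slow alcoholysis with a non-solvent amount of the benzylic alcohol, or phosphine-mediated Z-to-E leakage may spoil the carbonylation. The fallback replaces catalysis by halogen–lithium exchange. It sets out from 16: deprotonation with n-BuLi, bromine–lithium exchange with t-BuLi (2 equiv, THF, −78 °C; configurationally stable vinyllithium) and quenching with CO2 should give (2Z)-2-(hydroxymethyl)but-2-enoic acid F6. Selective O-alkylation of its carboxylate with 4-methoxybenzyl chloride (KHCO3, DMF) would return to the route at 17.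

Further compounds
F1 | step 6 | methyl 5,6-dimethoxy-7-oxabicyclo[2.2.1]hepta-2,5-diene-2-carboxylate (racemic) | COC(=O)C1=CC2OC1C(OC)=C2OC
F2 | step 6 | methyl 3-hydroxy-4,5-dimethoxybenzoate | COC(=O)c1cc(O)c(OC)c(OC)c1
F3 | step 6 | methyl 3-[(tert-butyldimethylsilyl)oxy]-4,5-dimethoxybenzoate | COC(=O)c1cc(O[Si](C)(C)C(C)(C)C)c(OC)c(OC)c1
F4 | step 6 | 3-[(tert-butyldimethylsilyl)oxy]-N,4,5-trimethoxy-N-methylbenzamide | CON(C)C(=O)c1cc(O[Si](C)(C)C(C)(C)C)c(OC)c(OC)c1
F5 | step 14 | (1R)-1-{3-[(tert-butyldimethylsilyl)oxy]-4,5-dimethoxyphenyl}propan-1-ol | O[C@H](CC)c1cc(O[Si](C)(C)C(C)(C)C)c(OC)c(OC)c1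
F6 | step 11 | (2Z)-2-(hydroxymethyl)but-2-enoic acid | C/C=C(/CO)C(=O)O
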